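## Retrosynthetic overview

1. The target is reached by global hydrogenolysis of its hexabenzyl derivative (two benzyl esters, four aryl benzyl ethers).
2. The hexabenzyl bis-ketal is cut at the one C–C bond between the two C14 halves: the acetal carbon of a fulvic-acid-type pyranochromenone bis(methyl acetal) and the diketone CH2 of a ring-opened citromycetin triketone. A chiral Brønsted acid sets this centre, then double transketalisation in the same flask closes the 1,3-dioxane ring and, last, the dihydropyranone ring.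
3. Electrophile: chromone ring first (acetophenone + formate), then the C-5 carboxyl (ortho-formylation, oxidation), the C-3 formyl (enaminone, Vilsmeier), and the pyran ring by hetero-Diels–Alder reaction with 2-methoxypropene, followed by oxidation-level adjustment.
4. Nucleophile: chromanone ring first (Friedel–Crafts acylation/O-alkylation of benzenetriol with 3-chloropropanoic acid), then the C-5 carboxyl, then the C4 side chain by two acylations.
5. Both aromatic rings come from p-benzoquinone through the Thiele–Winter triacetate.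

Labels used below: Ca = ketal carbon next to the chromone CH2; Cm = O–CH methine on chromone C-3; Cf = ring-fusion CH next to the ketone; Cb = ketal carbon of the dihydropyranone.

Assumption: the route is written for the enantiomer of the BINOL-derived acid that gives the required (S) configuration at Cm (to be confirmed on the first run), and the other three centres are those of the thermodynamically preferred cis-fused bis-ketal.

## Route

Step 1
Reactants: 1 p-benzoquinone
Product: 2 benzene-1,2,4-triyl triacetate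
Conditions: Ac2O, H2SO4 (cat.), 40–50 °C
Reagents that add atoms: acetic anhydride CC(=O)OC(C)=O
Why: Thiele–Winter acetoxylation, in which acid-promoted conjugate addition of acetate to the quinone, enolisation and O-acetylation give the 1,2,4-trioxygenated benzene in one step.

Step 2
Reactants: 2 benzene-1,2,4-triyl triacetate
Product: 3 1-(2,4,5-trihydroxyphenyl)ethan-1-one
Conditions: ZnCl2, AcOH, 140 °C; then 1 M HCl, 80 °C
Reagents that add atoms: none
Why: Fries rearrangement (Nencki conditions) moves one acetyl group to the ring carbon ortho and para to two oxygens, and the two remaining acetates are hydrolysed.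

Step 3
Reactants: 3 1-(2,4,5-trihydroxyphenyl)ethan-1-one
Product: 4 1-[4-(benzyloxy)-2,5-dihydroxyphenyl]ethan-1-one
Conditions: BnCl (1.05 equiv), NaHCO3, NaI (cat.), DMF, 40 °C, N2
Reagents that add atoms: benzyl chloride ClCc1ccccc1
Why: Williamson etherification under weak-base control, since only the 4-OH para to the acetyl group is acidic enough for bicarbonate (the 2-OH is chelated, the 5-OH is not conjugated to the ketone).

Step 4
Reactants: 4 1-[4-(benzyloxy)-2,5-dihydroxyphenyl]ethan-1-one
Product: 6 7-(benzyloxy)-6-hydroxy-4H-chromen-4-one, via 7-(benzyloxy)-2,6-dihydroxychroman-4-one 5 (not isolated)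
Conditions: NaH (4 equiv), HCO2Et, THF, 0 °C to rt; then conc. HCl, AcOH, 60 °C
Reagents that add atoms: ethyl formate CCOC=O
Why: Claisen condensation of the methyl ketone with formate gives the cyclic hemiacetal, which loses water under acid to the chromone (classical chromone synthesis), any aryl formate being cleaved in the acid stage.

Step 5
Reactants: 6 7-(benzyloxy)-6-hydroxy-4H-chromen-4-one
Product: 7 7-(benzyloxy)-6-hydroxy-4-oxo-4H-chromene-5-carbaldehyde
Conditions: MgCl2, Et3N, (CH2O)n, MeCN, reflux; 1 M HCl work-up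
Reagents that add atoms: formaldehyde (from paraformaldehyde) C=O
Why: Casnati–Skattebøl ortho-formylation, in which the magnesium phenoxide delivers formaldehyde only to an ortho carbon, and C-5 is the single free ortho position because C-7 carries the benzyl ether.

Step 6
Reactants: 7 7-(benzyloxy)-6-hydroxy-4-oxo-4H-chromene-5-carbaldehyde
Product: 8 7-(benzyloxy)-6-hydroxy-4-oxo-4H-chromene-5-carboxylic acid
Conditions: NaClO2, NaH2PO4, 2-methyl-2-butene, t-BuOH/THF/H2O, 0 °C to rt
Reagents that add atoms: sodium chlorite [Na+].[O-]Cl=O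
Why: Pinnick oxidation takes the aldehyde to the acid without touching the chromone or the benzyl ether, the alkene scavenging hypochlorite.

Step 7
Reactants: 8 7-(benzyloxy)-6-hydroxy-4-oxo-4H-chromene-5-carboxylic acid
Product: 9 benzyl 6,7-bis(benzyloxy)-4-oxo-4H-chromene-5-carboxylate
Conditions: BnBr (2.5 equiv), K2CO3, DMF, 50 °C
Reagents that add atoms: benzyl bromide BrCc1ccccc1
Why: double Williamson-type alkylation of the carboxylate and the phenoxide puts all three acidic groups under one hydrogenolysable protecting group.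

Step 8
Reactants: 9 benzyl 6,7-bis(benzyloxy)-4-oxo-4H-chromene-5-carboxylate
Product: 10 benzyl 2,3-bis(benzyloxy)-5-hydroxy-6-[(2E)-3-(pyrrolidin-1-yl)prop-2-enoyl]benzoate
Conditions: pyrrolidine (2 equiv), EtOH, rt
Reagents that add atoms: pyrrolidine C1CCNC1
Why: aza-Michael addition of the amine at C-2 followed by retro-oxa-Michael ring opening turns the chromone into the o-hydroxyaryl enaminone, whose α-carbon is nucleophilic, while the hindered benzyl ester is not aminolysed at room temperature.

Step 9
Reactants: 10 benzyl 2,3-bis(benzyloxy)-5-hydroxy-6-[(2E)-3-(pyrrolidin-1-yl)prop-2-enoyl]benzoate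
Product: 11 benzyl 6,7-bis(benzyloxy)-3-formyl-4-oxo-4H-chromene-5-carboxylate
Conditions: POCl3, DMF, 0 to 50 °C; aq. NaOAc
Reagents that add atoms: N,N-dimethylformamide CN(C)C=O; water O
Why: Vilsmeier–Haack formylation at the enaminone α-carbon, ring closure by the phenol with loss of pyrrolidine and hydrolysis of the iminium salt give the 3-formylchromone.

Step 10
Reactants: 11 benzyl 6,7-bis(benzyloxy)-3-formyl-4-oxo-4H-chromene-5-carboxylate; 12 2-methoxypropene
Product: 13 benzyl 7,8-bis(benzyloxy)-3-methoxy-3-methyl-10-oxo-4,4a-dihydro-3H,10H-pyrano[4,3-b]chromene-9-carboxylate (mixture of diastereomers)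
Conditions: 12 (10 equiv), K2CO3 (trace), toluene, 80 °C, sealed tube
Reagents that add atoms: none
Why: inverse-electron-demand hetero-Diels–Alder reaction of the 1-oxadiene (formyl C=O with the chromone C2=C3 bond) and the electron-rich enol ether builds the pyran ring with the methyl ketal carbon in place, and both new stereocentres are erased later.

Step 11
Reactants: 13 benzyl 7,8-bis(benzyloxy)-3-methoxy-3-methyl-10-oxo-4,4a-dihydro-3H,10H-pyrano[4,3-b]chromene-9-carboxylate
Product: 15 benzyl 7,8-bis(benzyloxy)-1,3-dimethoxy-3-methyl-10-oxo-4,10-dihydro-1H,3H-pyrano[4,3-b]chromene-9-carboxylate (mixture of diastereomers), via 10a-bromo-1-methoxy adduct 14 (not isolated)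
Conditions: NBS, NaHCO3, MeOH/CH2Cl2, −20 °C; then DBU, 0 °C to rt
Reagents that add atoms: methanol CO
Why: bromo-methoxylation of the enol ether followed by E2 loss of HBr across C-4a/C-10a restores the chromone and leaves C-1 as a methyl acetal, that is, a masked oxocarbenium ion.

Step 12
Reactants: 2 benzene-1,2,4-triyl triacetate
Product: 16 benzene-1,2,4-triol
Conditions: HCl (cat.), MeOH, reflux, N2
Reagents that add atoms: none
Why: acid-catalysed transesterification (methanolysis) frees the air-sensitive triol, which is used at once.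

Step 13
Reactants: 16 benzene-1,2,4-triol; 17 3-chloropropanoic acid
Product: 19 6,7-dihydroxychroman-4-one, via 3-chloro-1-(2,4,5-trihydroxyphenyl)propan-1-one 18 (not isolated)
Conditions: TfOH, 80 °C; then 2 M NaOH, Na2S2O4, 0 °C, N2; HCl
Reagents that add atoms: none
Why: Friedel–Crafts acylation at the carbon ortho and para to two hydroxyls, then intramolecular Williamson O-alkylation by the ortho phenoxide, closes the chromanone ring.

Step 14
Reactants: 19 6,7-dihydroxychroman-4-one
Product: 20 7-(benzyloxy)-6-hydroxychroman-4-one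
Conditions: BnCl (1.05 equiv), NaHCO3, NaI (cat.), DMF, 40 °C, N2
Reagents that add atoms: benzyl chloride ClCc1ccccc1
Why: Williamson etherification under weak-base control, the 7-OH para to the ketone-bearing carbon being the more acidic of the two phenols.

Step 15
Reactants: 20 7-(benzyloxy)-6-hydroxychroman-4-one
Product: 21 7-(benzyloxy)-6-hydroxy-4-oxochromane-5-carbaldehyde
Conditions: MgCl2, Et3N, (CH2O)n, MeCN, reflux; 1 M HCl work-up
Reagents that add atoms: formaldehyde (from paraformaldehyde) C=O
Why: Casnati–Skattebøl ortho-formylation through the magnesium phenoxide, C-5 being the only free ortho position and phenoxide-directed delivery being faster than aldol chemistry at the ketone α-carbon.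

Step 16
Reactants: 21 7-(benzyloxy)-6-hydroxy-4-oxochromane-5-carbaldehyde
Product: 22 7-(benzyloxy)-6-hydroxy-4-oxochromane-5-carboxylic acid
Conditions: NaClO2, NaH2PO4, 2-methyl-2-butene, t-BuOH/THF/H2O, 0 °C to rt
Reagents that add atoms: sodium chlorite [Na+].[O-]Cl=O
Why: Pinnick oxidation is selective for the aldehyde and leaves the ketone, the phenol and the benzyl ether intact.

Step 17
Reactants: 22 7-(benzyloxy)-6-hydroxy-4-oxochromane-5-carboxylic acid
Product: 23 benzyl 6,7-bis(benzyloxy)-4-oxochromane-5-carboxylate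
Conditions: BnBr (2.5 equiv), K2CO3, DMF, 50 °C
Reagents that add atoms: benzyl bromide BrCc1ccccc1
Why: double Williamson-type alkylation of carboxylate and phenoxide, carbonate being too weak a base to C-benzylate the ketone.

Step 18
Reactants: 23 benzyl 6,7-bis(benzyloxy)-4-oxochromane-5-carboxylate; 24 acetyl chloride
Product: 25 benzyl 3-acetyl-6,7-bis(benzyloxy)-4-hydroxy-2H-chromene-5-carboxylate (enol form of the 3-acetylchromanone)
Conditions: MgBr2·OEt2, i-Pr2NEt, CH2Cl2, rt
Reagents that add atoms: none
Why: soft enolisation to the magnesium enolate and C-acylation (direct crossed-Claisen acylation) give the β-diketone under conditions too mild to harm the benzyl ester.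

Step 19
Reactants: 25 benzyl 3-acetyl-6,7-bis(benzyloxy)-4-hydroxy-2H-chromene-5-carboxylate; 26 N-methoxy-N-methylacetamide
Product: 27 benzyl 6,7-bis(benzyloxy)-4-hydroxy-3-(3-oxobutanoyl)-2H-chromene-5-carboxylate
Conditions: LiN(iPr)2 (3.3 equiv), THF, −78 to −20 °C; then 26, −78 to 0 °C; sat. NH4Cl
Reagents that add atoms: none
Why: Hauser–Harris dianion acylation, in which the second deprotonation occurs at the acetyl methyl group and the terminal carbanion is acylated by the Weinreb amide, whose chelated tetrahedral adduct prevents over-addition.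

Step 20
Reactants: 15 benzyl 7,8-bis(benzyloxy)-1,3-dimethoxy-3-methyl-10-oxo-4,10-dihydro-1H,3H-pyrano[4,3-b]chromene-9-carboxylate; 27 benzyl 6,7-bis(benzyloxy)-4-hydroxy-3-(3-oxobutanoyl)-2H-chromene-5-carboxylate
Product: 29 hexabenzyl bis-ketal (the two benzyl esters plus four aryl benzyl ethers of 30; Ca R/Cm S/Cf S/Cb S), via C-alkylated methyl ketal 28 (not isolated)
Conditions: 3,3'-bis(2,4,6-triisopropylphenyl)-1,1'-binaphthyl-2,2'-diyl N-(trifluoromethylsulfonyl)phosphoramide (10 mol %, one enantiomer, whichever gives S at Cm), 5 Å MS, toluene, −30 °C to rt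
Reagents that add atoms: none
Why: chiral Brønsted acid-catalysed oxocarbenium alkylation, in which the acetal ionises to an ion pair with the chiral anion (hydrogen-bonded to the diketone enol) so that the enol attacks one face and sets Cm (S), after which the same acid drives double transketalisation to the only strain-free cis-fused bis-ketal and thereby sets Ca, Cf and Cb under thermodynamic control.

Step 21
Reactants: 29 hexabenzyl bis-ketal
Product: 30 CNP0230818.1 (Ca R/Cm S/Cf S/Cb S)
Conditions: H2 (1 atm), 10% Pd/C, THF/MeOH, rt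
Reagents that add atoms: none
Why: hydrogenolysis of the four aryl benzyl ethers and two benzyl esters is neutral, so the bis-ketal, the tetrasubstituted chromone and vinylogous-ester double bonds and all four stereocentres are left as they are.

## Compound list

1 | p-benzoquinone | O=C1C=CC(=O)C=C1 | starting material
2 | benzene-1,2,4-triyl triacetate | CC(=O)Oc1ccc(OC(C)=O)c(OC(C)=O)c1 | intermediate
3 | 1-(2,4,5-trihydroxyphenyl)ethan-1-one | CC(=O)c1cc(O)c(O)cc1O | intermediate
4 | 1-[4-(benzyloxy)-2,5-dihydroxyphenyl]ethan-1-one | CC(=O)c1cc(O)c(OCc2ccccc2)cc1O | intermediate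
5 | 7-(benzyloxy)-2,6-dihydroxychroman-4-one (formed in the flask, racemic) | OC1CC(=O)c2cc(O)c(OCc3ccccc3)cc2O1 | intermediate
6 | 7-(benzyloxy)-6-hydroxy-4H-chromen-4-one | O=c1ccoc2cc(OCc3ccccc3)c(O)cc12 | intermediate
7 | 7-(benzyloxy)-6-hydroxy-4-oxo-4H-chromene-5-carbaldehyde | O=Cc1c(O)c(OCc2ccccc2)cc2occc(=O)c12 | intermediate
8 | 7-(benzyloxy)-6-hydroxy-4-oxo-4H-chromene-5-carboxylic acid | O=C(O)c1c(O)c(OCc2ccccc2)cc2occc(=O)c12 | intermediate
9 | benzyl 6,7-bis(benzyloxy)-4-oxo-4H-chromene-5-carboxylate | O=C(OCc1ccccc1)c1c(OCc2ccccc2)c(OCc2ccccc2)cc2occc(=O)c12 | intermediate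
10 | benzyl 2,3-bis(benzyloxy)-5-hydroxy-6-[(2E)-3-(pyrrolidin-1-yl)prop-2-enoyl]benzoate | O=C(/C=C/N1CCCC1)c1c(O)cc(OCc2ccccc2)c(OCc2ccccc2)c1C(=O)OCc1ccccc1 | intermediate
11 | benzyl 6,7-bis(benzyloxy)-3-formyl-4-oxo-4H-chromene-5-carboxylate | O=Cc1coc2cc(OCc3ccccc3)c(OCc3ccccc3)c(C(=O)OCc3ccccc3)c2c1=O | intermediate
12 | 2-methoxypropene | COC(C)=C | starting material
13 | benzyl 7,8-bis(benzyloxy)-3-methoxy-3-methyl-10-oxo-4,4a-dihydro-3H,10H-pyrano[4,3-b]chromene-9-carboxylate (mixture of diastereomers) | COC1(C)CC2Oc3cc(OCc4ccccc4)c(OCc4ccccc4)c(C(=O)OCc4ccccc4)c3C(=O)C2=CO1 | intermediate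
14 | benzyl 7,8-bis(benzyloxy)-10a-bromo-1,3-dimethoxy-3-methyl-10-oxo-1,3,4,4a,10,10a-hexahydropyrano[4,3-b]chromene-9-carboxylate (formed in the flask, mixture of diastereomers) | COC1OC(C)(OC)CC2Oc3cc(OCc4ccccc4)c(OCc4ccccc4)c(C(=O)OCc4ccccc4)c3C(=O)C12Br | intermediate
15 | benzyl 7,8-bis(benzyloxy)-1,3-dimethoxy-3-methyl-10-oxo-4,10-dihydro-1H,3H-pyrano[4,3-b]chromene-9-carboxylate (mixture of diastereomers) | COC1OC(C)(OC)Cc2oc3cc(OCc4ccccc4)c(OCc4ccccc4)c(C(=O)OCc4ccccc4)c3c(=O)c12 | intermediate
16 | benzene-1,2,4-triol | Oc1ccc(O)c(O)c1 | intermediate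
17 | 3-chloropropanoic acid | OC(=O)CCCl | starting material
18 | 3-chloro-1-(2,4,5-trihydroxyphenyl)propan-1-one (formed in the flask) | O=C(CCCl)c1cc(O)c(O)cc1O | intermediate
19 | 6,7-dihydroxychroman-4-one | O=C1CCOc2cc(O)c(O)cc12 | intermediate
20 | 7-(benzyloxy)-6-hydroxychroman-4-one | O=C1CCOc2cc(OCc3ccccc3)c(O)cc12 | intermediate
21 | 7-(benzyloxy)-6-hydroxy-4-oxochromane-5-carbaldehyde | O=Cc1c(O)c(OCc2ccccc2)cc2OCCC(=O)c12 | intermediate
22 | 7-(benzyloxy)-6-hydroxy-4-oxochromane-5-carboxylic acid | O=C(O)c1c(O)c(OCc2ccccc2)cc2OCCC(=O)c12 | intermediate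
23 | benzyl 6,7-bis(benzyloxy)-4-oxochromane-5-carboxylate | O=C(OCc1ccccc1)c1c(OCc2ccccc2)c(OCc2ccccc2)cc2OCCC(=O)c12 | intermediate
24 | acetyl chloride | CC(Cl)=O | starting material
25 | benzyl 3-acetyl-6,7-bis(benzyloxy)-4-hydroxy-2H-chromene-5-carboxylate | CC(=O)C1=C(O)c2c(OC1)cc(OCc1ccccc1)c(OCc1ccccc1)c2C(=O)OCc1ccccc1 | intermediate
26 | N-methoxy-N-methylacetamide | CON(C)C(C)=O | starting material
27 | benzyl 6,7-bis(benzyloxy)-4-hydroxy-3-(3-oxobutanoyl)-2H-chromene-5-carboxylate | CC(=O)CC(=O)C1=C(O)c2c(OC1)cc(OCc1ccccc1)c(OCc1ccccc1)c2C(=O)OCc1ccccc1 | intermediate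
28 | C-alkylated methyl ketal (formed in the flask): the 1-methoxy group of 15 replaced by C-2 of the 1,3-dioxobutyl chain of 27, Cm (S), other centres undefined | COC1(C)Cc2oc3cc(OCc4ccccc4)c(OCc4ccccc4)c(C(=O)OCc4ccccc4)c3c(=O)c2[C@@H](O1)C(C(C)=O)C(=O)C1=C(O)c2c(OC1)cc(OCc1ccccc1)c(OCc1ccccc1)c2C(=O)OCc1ccccc1 | intermediate
29 | hexabenzyl bis-ketal: 30 with both CO2H as benzyl esters and all four phenols as benzyl ethers; Ca (R), Cm (S), Cf (S), Cb (S) | C[C@@]12Cc3oc4cc(OCc5ccccc5)c(OCc5ccccc5)c(C(=O)OCc5ccccc5)c4c(=O)c3[C@@H](O1)[C@H]1C(=O)C3=C(O[C@@]1(C)O2)c1c(cc(OCc2ccccc2)c(OCc2ccccc2)c1C(=O)OCc1ccccc1)OC3 | intermediate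
30 | CNP0230818.1, bis-ketal heterodimer of the fulvic acid and citromycetin cores; Ca (R), Cm (S), Cf (S), Cb (S) | C[C@@]12Cc3oc4cc(O)c(O)c(C(=O)O)c4c(=O)c3[C@@H](O1)[C@H]1C(=O)C3=C(O[C@@]1(C)O2)c1c(cc(O)c(O)c1C(=O)O)OC3 | target

## Step count and risks

Total step count: 21. Longest linear sequence: 13 steps (steps 1–11, then 20 and 21); the other branch runs through steps 1, 12–19, 20 and 21 (11 steps).

Most likely to fail:

Step 15 (ortho-formylation of 20). The site is hindered by the peri ketone, and the enolisable chromanone can undergo aldol or methylenation with formaldehyde. The fallback sets out from 20 and introduces the carbon by sigmatropic rearrangement instead of electrophilic formylation. O-allylation (allyl bromide, K2CO3, acetone) gives 6-(allyloxy)-7-(benzyloxy)chroman-4-one F1. Aromatic Claisen rearrangement (PhNEt2, 190 °C), which can only go to C-5 because C-7 is blocked, gives 5-allyl-7-(benzyloxy)-6-hydroxychroman-4-one F2. Double-bond migration with RuClH(CO)(PPh3)3 in toluene at 80 °C gives 7-(benzyloxy)-6-hydroxy-5-[(E)-prop-1-enyl]chroman-4-one F3. Ozonolysis (O3, CH2Cl2/MeOH, −78 °C; Me2S) then returns to the route at 21.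

Step 19 (dianion acylation of 25). The strongly basic trianion chemistry may attack the benzyl ester or give O-acylation. The fallback sets out from 25 and replaces the dianion by a neutral Mukaiyama-type acylation. TMSOTf/Et3N in CH2Cl2 at 0 °C gives benzyl 6,7-bis(benzyloxy)-4-(trimethylsilyloxy)-3-[1-(trimethylsilyloxy)ethenyl]-2H-chromene-5-carboxylate F4. Its terminal carbon is acylated by acetyl chloride 24 (CH2Cl2, −78 °C to rt, cat. TMSOTf), and aqueous acid work-up returns to the route at 27.

Step 20 (enantioselective coupling and bis-ketalisation). Risks are low enantioselectivity, attack through the ring carbon of the triketone instead of the CH2, or closure of the ketal through the wrong carbonyl. The fallback sets out from 27 and 15, fixes the constitution first and obtains the enantiomer by resolution instead of catalysis. Cyclodehydration of 27 (TFA, CH2Cl2, rt) gives benzyl 8,9-bis(benzyloxy)-2-methyl-4-oxo-4H,5H-pyrano[3,2-c]chromene-10-carboxylate F5, in which only the pyranone C-3 is nucleophilic and the pyranone oxygen is already bonded to Cb. F5 and 15 are joined with TMSOTf in CH2Cl2 at −40 °C, then equilibrated with one equivalent of water and camphorsulfonic acid at rt, to give the racemic bis-ketal, a 1:1 mixture of 29 and its enantiomer F6. Preparative HPLC on an amylose tris(3,5-dimethylphenylcarbamate) phase removes F6 and returns to the route at 29.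

Further compounds
F1 | step 15 | 6-(allyloxy)-7-(benzyloxy)chroman-4-one | C=CCOc1cc2C(=O)CCOc2cc1OCc1ccccc1
F2 | step 15 | 5-allyl-7-(benzyloxy)-6-hydroxychroman-4-one | C=CCc1c(O)c(OCc2ccccc2)cc2OCCC(=O)c12
F3 | step 15 | 7-(benzyloxy)-6-hydroxy-5-[(E)-prop-1-enyl]chroman-4-one | C/C=C/c1c(O)c(OCc2ccccc2)cc2OCCC(=O)c12
F4 | step 19 | benzyl 6,7-bis(benzyloxy)-4-(trimethylsilyloxy)-3-[1-(trimethylsilyloxy)ethenyl]-2H-chromene-5-carboxylate | C=C(O[Si](C)(C)C)C1=C(O[Si](C)(C)C)c2c(OC1)cc(OCc1ccccc1)c(OCc1ccccc1)c2C(=O)OCc1ccccc1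
F5 | step 20 | benzyl 8,9-bis(benzyloxy)-2-methyl-4-oxo-4H,5H-pyrano[3,2-c]chromene-10-carboxylate | CC1=CC(=O)C2=C(O1)c1c(OC2)cc(OCc2ccccc2)c(OCc2ccccc2)c1C(=O)OCc1ccccc1
F6 | step 20 | enantiomer of 29; Ca (S), Cm (R), Cf (R), Cb (R) | C[C@]12Cc3oc4cc(OCc5ccccc5)c(OCc5ccccc5)c(C(=O)OCc5ccccc5)c4c(=O)c3[C@H](O1)[C@@H]1C(=O)C3=C(O[C@]1(C)O2)c1c(cc(OCc2ccccc2)c(OCc2ccccc2)c1C(=O)OCc1ccccc1)OC3
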